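**Retrosynthetic overview**

- The target is reached from its C2''-epimer, the 2,3-cis,2'',3''-cis biflavanone, by epimerisation of the hydroxyphenyl half through its ring-B p-quinone methide. The methoxyphenyl half cannot open this way and keeps its cis ring.
- Key disconnection: both aryl ether bonds O1–C8a and O1''–C8a'' and both ketone bonds C4–C4a and C4''–C4a'' are cut, giving an exo,exo cis-fused bis-γ-lactone (3,6-diaryl-furo[3,4-c]furan-1,4-dione) and two equivalents of one 2,4-bis(benzyloxy)-6-fluorophenyllithium.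
- Enabling feature: each pyranone oxygen lies 1,4 to the C4 carbon of the other half (O1–C2–C3–C3''–C4'' and O1''–C2''–C3''–C3–C4). The C2–C3–C3''–C2'' chain with both C4 carbons therefore folds into a dilactone that masks both alkoxides and both acyl groups, and the two rings A are identical.
- The dilactone comes from DDQ double oxidative lactonisation of (2R,3R)-2,3-bis(4-hydroxybenzyl)succinic acid, made by auxiliary-controlled oxidative enolate homocoupling of two molecules of one N-acyloxazolidinone; the two homotopic phenols are then differentiated (OMe/OBn).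
- Ring order: rings A and B are bought as arenes; the two temporary lactone rings form in step 5; both rings C form together in step 10.

Key step: step 10

Assumption: the oxidative enolate coupling is taken to follow the facial bias of auxiliary-controlled alkylation, so that the (S)-oxazolidinone gives the (2R,3R) diacid, and 2,3-trans is taken to be the thermodynamically preferred arrangement of the hydroxyphenyl-bearing pyranone ring.

**Route**

Step 1
Reactants: 1 3-[4-(benzyloxy)phenyl]propanoic acid; 2 (S)-4-benzyl-2-oxazolidinone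
Product: 3 (S)-4-benzyl-3-{3-[4-(benzyloxy)phenyl]propanoyl}oxazolidin-2-one
Conditions: t-BuCOCl, Et3N, THF, −20 °C; then LiCl, 2, −20 → 23 °C
Reagents that add atoms: none
Why: N-acylation of the oxazolidinone through the mixed pivalic anhydride, in which no stereocentre is formed and the auxiliary centre is untouched.

Step 2
Reactants: 3 (S)-4-benzyl-3-{3-[4-(benzyloxy)phenyl]propanoyl}oxazolidin-2-one (2 equiv)
Product: 4 (2R,3R)-2,3-bis[4-(benzyloxy)benzyl]-1,4-bis[(S)-4-benzyl-2-oxooxazolidin-3-yl]butane-1,4-dione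
Conditions: LiN(i-Pr)2 (1.05 equiv per 3), THF, −78 °C; then TiCl4 (1.1 equiv per 3), −78 → 0 °C
Reagents that add atoms: none
Why: Oxidative homocoupling in which two molecules of the chelated Z-enolate of the chiral N-acyloxazolidinone 3 are joined at their α-carbons (tetravalent titanium is reduced to trivalent titanium); each new stereocentre should be set by bond formation on the enolate face opposite the 4-benzyl group, so that the (S)-auxiliary gives the C2-symmetric (R,R) dimer.

Step 3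
Reactants: 4 (2R,3R)-2,3-bis[4-(benzyloxy)benzyl]-1,4-bis[(S)-4-benzyl-2-oxooxazolidin-3-yl]butane-1,4-dione
Product: 5 (2R,3R)-2,3-bis[4-(benzyloxy)benzyl]succinic acid
Conditions: LiOH, H2O2, THF/H2O, 0 °C; Na2SO3; then HCl (aq) to pH 2
Reagents that add atoms: hydrogen peroxide, OO (as LiOOH; supplies the hydroxyl oxygen of each carboxylic acid)
Why: Hydroperoxide cleavage of the exocyclic imide carbonyls, which is selective for that carbonyl and should not enolise the α-stereocentres, so both are kept and the auxiliary is recovered.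

Step 4
Reactants: 5 (2R,3R)-2,3-bis[4-(benzyloxy)benzyl]succinic acid
Product: 6 (2R,3R)-2,3-bis(4-hydroxybenzyl)succinic acid
Conditions: H2 (1 atm), 10% Pd/C, MeOH/EtOAc, 23 °C
Reagents that add atoms: none
Why: Hydrogenolysis of the two aryl benzyl ethers, which touches neither stereocentre and frees the phenols needed for quinone methide formation.

Step 5
Reactants: 6 (2R,3R)-2,3-bis(4-hydroxybenzyl)succinic acid
Product: 7 (3S,3aS,6S,6aS)-3,6-bis(4-hydroxyphenyl)tetrahydro-1H,3H-furo[3,4-c]furan-1,4-dione (cis-fused, both aryl groups exo)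
Conditions: DDQ (2.1 equiv), 1,4-dioxane, 23 °C
Reagents that add atoms: none
Why: DDQ dehydrogenation of each 4-alkylphenol to a p-quinone methide and 5-exo-trig addition of the carboxylic acid 1,4 to it, in which the (R,R) core allows only the cis-fused bicycle and each aryl carbon is set trans to the neighbouring carbonyl substituent (aryl exo), the kinetic and, through reversible quinone methide formation, the thermodynamic outcome.

Step 6
Reactants: 7 (3S,3aS,6S,6aS)-3,6-bis(4-hydroxyphenyl)tetrahydro-1H,3H-furo[3,4-c]furan-1,4-dione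
Product: 8 (3S,3aS,6S,6aS)-3-(4-hydroxyphenyl)-6-(4-methoxyphenyl)tetrahydro-1H,3H-furo[3,4-c]furan-1,4-dione
Conditions: MeOH (1.0 equiv), PPh3, i-PrO2CN=NCO2i-Pr (DIAD), THF, 0 → 23 °C; recovered 7 recycled
Reagents that add atoms: methanol, CO
Why: Mitsunobu etherification of a phenol under near-neutral conditions; the two phenols of C2-symmetric 7 are homotopic, so mono-methylation can give only one mono-ether, and no stereocentre is involved.

Step 7
Reactants: 8 (3S,3aS,6S,6aS)-3-(4-hydroxyphenyl)-6-(4-methoxyphenyl)tetrahydro-1H,3H-furo[3,4-c]furan-1,4-dione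
Product: 9 (3S,3aS,6S,6aS)-3-[4-(benzyloxy)phenyl]-6-(4-methoxyphenyl)tetrahydro-1H,3H-furo[3,4-c]furan-1,4-dione
Conditions: BnOH, PPh3, i-PrO2CN=NCO2i-Pr (DIAD), THF, 0 → 23 °C
Reagents that add atoms: benzyl alcohol, OCc1ccccc1
Why: Mitsunobu benzylation of the remaining phenol, which avoids a free phenoxide next to the benzylic lactone C–O bond and leaves all four stereocentres untouched.

Step 8
Reactants: 10 5-fluorobenzene-1,3-diol
Product: 11 1,3-bis(benzyloxy)-5-fluorobenzene
Conditions: BnBr (2.2 equiv), K2CO3, DMF, 23 °C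
Reagents that add atoms: benzyl bromide, BrCc1ccccc1
Why: Williamson ether synthesis on both phenols.

Step 9
Reactants: 11 1,3-bis(benzyloxy)-5-fluorobenzene
Product: 12 1,5-bis(benzyloxy)-2-bromo-3-fluorobenzene
Conditions: NBS, MeCN, 0 °C
Reagents that add atoms: N-bromosuccinimide, O=C1CCC(=O)N1Br
Why: Electrophilic aromatic bromination para to one benzyloxy group and ortho to the other, at the less hindered doubly activated position next to fluorine and not between the two ethers.

Step 10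
Reactants: 9 (3S,3aS,6S,6aS)-3-[4-(benzyloxy)phenyl]-6-(4-methoxyphenyl)tetrahydro-1H,3H-furo[3,4-c]furan-1,4-dione; 12 1,5-bis(benzyloxy)-2-bromo-3-fluorobenzene (2.05 equiv)
Product: 16 (2S,3S)-5,7-bis(benzyloxy)-3-{(2S,3S)-5,7-bis(benzyloxy)-2-[4-(benzyloxy)phenyl]-4-oxochroman-3-yl}-2-(4-methoxyphenyl)chroman-4-one (both pyranone rings 2,3-cis), via aryllithium 13 (not isolated), via dilithium bis-lactolate 14 (not isolated), via dilithium dialkoxide 15 (not isolated)
Conditions: 12, t-BuLi (4.1 equiv), THF, −78 °C; add 9, −78 °C, 1 h; DMPU, −78 → 23 °C; NH4Cl (aq)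
Reagents that add atoms: none
Why: Proposed new method: two equivalents of aryllithium 13 add at −78 °C to the two lactone carbonyls of 9 to give bis-lactolate 14, which on warming opens to the bis(2-fluoroaryl ketone) dialkoxide 15; each benzylic alkoxide then attacks the fluorine-bearing ring carbon ortho to the ketone of its own half (Meisenheimer adduct stabilised by the C4 carbonyl, loss of LiF), so that O1–C8a and O1''–C8a'' form and each five-membered lactone is traded for a six-membered pyranone, a formal insertion of an aryne unit into each acyl–oxygen bond. The closest known reaction types are the mono-addition of aryllithiums to lactones to give lactols or keto alcohols and the intramolecular SNAr of alkoxides on ortho-fluoroaryl ketones that gives chroman-4-ones. Both rings C close in the same mode, an intramolecular addition–elimination at an aromatic carbon that is 6-endo with respect to the C4a=C8a bond conjugated to the ketone; the seven-membered closure onto the aryl ring of the other half and displacement of the ortho benzyloxy group in place of fluoride should both be much slower. No stereocentre is created: C2, C3, C3'' and C2'' come from the dilactone and no bond to any of them is made or broken, so the exo,exo dilactone is translated into the 2,3-cis,2'',3''-cis biflavanone, the kinetic arrangement that a closure through O1–C2 would not deliver. The step needs mono-addition at each carbonyl (secured by the lactolate, which persists at −78 °C, and by the two ortho substituents of the resulting aryl ketone), addition and not enolisation of the lactone (fast carbonyl addition at −78 °C), and SNAr faster than retro-aldol cleavage or α-epimerisation of the aldolates (fluoride as leaving group, ortho-carbonyl activation, DMPU to loosen the lithium alkoxides).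

Step 11
Reactants: 16 (2S,3S)-5,7-bis(benzyloxy)-3-{(2S,3S)-5,7-bis(benzyloxy)-2-[4-(benzyloxy)phenyl]-4-oxochroman-3-yl}-2-(4-methoxyphenyl)chroman-4-one
Product: 17 (2S,3S)-5,7-dihydroxy-3-[(2S,3S)-5,7-dihydroxy-2-(4-hydroxyphenyl)-4-oxochroman-3-yl]-2-(4-methoxyphenyl)chroman-4-one
Conditions: H2 (1 atm), 10% Pd/C, EtOAc/MeOH, 23 °C
Reagents that add atoms: none
Why: Neutral hydrogenolysis of the five aryl benzyl ethers, which should spare the methyl ether, the ketones and the ring-C ether bonds (their oxygens are part of vinylogous esters) and does not enolise C3 or C3''.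

Step 12
Reactants: 17 (2S,3S)-5,7-dihydroxy-3-[(2S,3S)-5,7-dihydroxy-2-(4-hydroxyphenyl)-4-oxochroman-3-yl]-2-(4-methoxyphenyl)chroman-4-one
Product: 18 (2S,3S)-5,7-dihydroxy-3-[(2R,3S)-5,7-dihydroxy-2-(4-hydroxyphenyl)-4-oxochroman-3-yl]-2-(4-methoxyphenyl)chroman-4-one (target)
Conditions: NaHCO3/Na2CO3 buffer (pH ca. 9.5), MeOH/H2O, argon, 23–40 °C; then dilute HCl to pH 5
Reagents that add atoms: none
Why: Base-mediated C2 epimerisation of a 4'-hydroxyflavanone, in which the 4'''-phenoxide expels the ring-A aryloxide to give a p-quinone methide that recloses (6-exo oxa-Michael) under thermodynamic control from the adjacent C3'' centre to the 2'',3''-trans ring, while C3'' is untouched and the 4'-O-methylated half cannot open this way and should keep its cis ring.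

**Compound list**

1 | 3-[4-(benzyloxy)phenyl]propanoic acid | OC(=O)CCc1ccc(OCc2ccccc2)cc1 | starting material
2 | (S)-4-benzyl-2-oxazolidinone | O=C1N[C@@H](Cc2ccccc2)CO1 | starting material
3 | (S)-4-benzyl-3-{3-[4-(benzyloxy)phenyl]propanoyl}oxazolidin-2-one | O=C(CCc1ccc(OCc2ccccc2)cc1)N1[C@@H](Cc2ccccc2)COC1=O | intermediate
4 | (2R,3R)-2,3-bis[4-(benzyloxy)benzyl]-1,4-bis[(S)-4-benzyl-2-oxooxazolidin-3-yl]butane-1,4-dione | O=C(N1[C@@H](Cc2ccccc2)COC1=O)[C@H](Cc1ccc(OCc2ccccc2)cc1)[C@@H](Cc1ccc(OCc2ccccc2)cc1)C(=O)N1[C@@H](Cc2ccccc2)COC1=O | intermediate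
5 | (2R,3R)-2,3-bis[4-(benzyloxy)benzyl]succinic acid | OC(=O)[C@H](Cc1ccc(OCc2ccccc2)cc1)[C@@H](Cc1ccc(OCc2ccccc2)cc1)C(O)=O | intermediate
6 | (2R,3R)-2,3-bis(4-hydroxybenzyl)succinic acid | OC(=O)[C@H](Cc1ccc(O)cc1)[C@@H](Cc1ccc(O)cc1)C(O)=O | intermediate
7 | (3S,3aS,6S,6aS)-3,6-bis(4-hydroxyphenyl)tetrahydro-1H,3H-furo[3,4-c]furan-1,4-dione | Oc1ccc(cc1)[C@H]1OC(=O)[C@@H]2[C@@H](c3ccc(O)cc3)OC(=O)[C@H]12 | intermediate
8 | (3S,3aS,6S,6aS)-3-(4-hydroxyphenyl)-6-(4-methoxyphenyl)tetrahydro-1H,3H-furo[3,4-c]furan-1,4-dione | COc1ccc(cc1)[C@H]1OC(=O)[C@@H]2[C@@H](c3ccc(O)cc3)OC(=O)[C@H]12 | intermediate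
9 | (3S,3aS,6S,6aS)-3-[4-(benzyloxy)phenyl]-6-(4-methoxyphenyl)tetrahydro-1H,3H-furo[3,4-c]furan-1,4-dione | COc1ccc(cc1)[C@H]1OC(=O)[C@@H]2[C@@H](c3ccc(OCc4ccccc4)cc3)OC(=O)[C@H]12 | intermediate
10 | 5-fluorobenzene-1,3-diol | Oc1cc(O)cc(F)c1 | starting material
11 | 1,3-bis(benzyloxy)-5-fluorobenzene | Fc1cc(OCc2ccccc2)cc(OCc2ccccc2)c1 | intermediate
12 | 1,5-bis(benzyloxy)-2-bromo-3-fluorobenzene | Fc1cc(OCc2ccccc2)cc(OCc2ccccc2)c1Br | intermediate
13 | [2,4-bis(benzyloxy)-6-fluorophenyl]lithium | [Li]c1c(F)cc(OCc2ccccc2)cc1OCc1ccccc1 | intermediate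
14 | dilithium (3S,3aS,6S,6aS)-1,4-bis[2,4-bis(benzyloxy)-6-fluorophenyl]-3-[4-(benzyloxy)phenyl]-6-(4-methoxyphenyl)hexahydrofuro[3,4-c]furan-1,4-bis(olate) (hemiketal centres undefined) | COc1ccc(cc1)[C@H]1OC(O[Li])(c3c(F)cc(OCc4ccccc4)cc3OCc3ccccc3)[C@@H]2[C@@H](c3ccc(OCc4ccccc4)cc3)OC(O[Li])(c3c(F)cc(OCc4ccccc4)cc3OCc3ccccc3)[C@H]12 | intermediate
15 | dilithium (1S,2S,3S,4S)-2,3-bis[2,4-bis(benzyloxy)-6-fluorobenzoyl]-1-[4-(benzyloxy)phenyl]-4-(4-methoxyphenyl)butane-1,4-bis(olate) | COc1ccc(cc1)[C@@H](O[Li])[C@@H](C(=O)c1c(F)cc(OCc2ccccc2)cc1OCc1ccccc1)[C@H](C(=O)c1c(F)cc(OCc2ccccc2)cc1OCc1ccccc1)[C@H](O[Li])c1ccc(OCc2ccccc2)cc1 | intermediate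
16 | (2S,3S)-5,7-bis(benzyloxy)-3-{(2S,3S)-5,7-bis(benzyloxy)-2-[4-(benzyloxy)phenyl]-4-oxochroman-3-yl}-2-(4-methoxyphenyl)chroman-4-one | COc1ccc([C@H]2Oc3cc(OCc4ccccc4)cc(OCc4ccccc4)c3C(=O)[C@H]2[C@@H]2C(=O)c3c(OCc4ccccc4)cc(OCc4ccccc4)cc3O[C@@H]2c2ccc(OCc3ccccc3)cc2)cc1 | intermediate
17 | (2S,3S)-5,7-dihydroxy-3-[(2S,3S)-5,7-dihydroxy-2-(4-hydroxyphenyl)-4-oxochroman-3-yl]-2-(4-methoxyphenyl)chroman-4-one | COc1ccc([C@H]2Oc3cc(O)cc(O)c3C(=O)[C@H]2[C@@H]2C(=O)c3c(O)cc(O)cc3O[C@@H]2c2ccc(O)cc2)cc1 | intermediate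
18 | (2S,3S)-5,7-dihydroxy-3-[(2R,3S)-5,7-dihydroxy-2-(4-hydroxyphenyl)-4-oxochroman-3-yl]-2-(4-methoxyphenyl)chroman-4-one | COc1ccc([C@H]2Oc3cc(O)cc(O)c3C(=O)[C@H]2[C@@H]2C(=O)c3c(O)cc(O)cc3O[C@H]2c2ccc(O)cc2)cc1 | target

**Step count**

Total: 12 steps. Longest linear sequence: 10 steps (steps 1–7, 10, 11, 12); steps 8–9 form the two-step side branch to the aryl bromide.

**Steps most likely to fail**

1. Step 10. The hindered aryllithium may deprotonate the lactone α-positions (followed by β-elimination of the benzylic carboxylate) in place of adding to the carbonyl. The lithium aldolates may undergo retro-aldol cleavage or α-epimerisation before the SNAr closure, and the aryllithium may lose LiF to an aryne. Fallback with known chemistry, from 9 back to 16: the two lactones are opened with MeNH(OMe)·HCl/AlMe3 (CH2Cl2, 0 °C) to the bis(N-methoxy-N-methylamide) diol F1, which is silylated at once (Et3SiCl, imidazole, DMF) to the bis(triethylsilyl) ether F2. Aryllithium 13 (2.2 equiv, THF, −78 °C) converts both Weinreb amides into the bis(2-fluoroaryl ketone) F3, HF·pyridine (THF, 0 °C) frees the bis(β-hydroxy ketone) F4, and Cs2CO3 in DMF at 23 °C closes both pyranone rings by intramolecular SNAr to give 16.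

2. Step 12. The equilibration may be incomplete or unselective: the quinone methide may tautomerise to the α-substituted chalcone, which would scramble C3''; ring opening may be slow because the ring-A hydroxyls ionise first; and the polyphenolate may be oxidised by air. Fallback, from 8 back to 18: 8 is silylated (t-BuMe2SiCl, imidazole, DMF) to the silyl ether dilactone F5, which is taken through the procedure of step 10 with aryllithium 13, by way of the silyl bis-lactolate F6 and the silyl dialkoxide F7, to the cis,cis tetrabenzyl silyl ether F8. Bu4NF in THF (0 → 23 °C, then AcOH) removes the silyl group and leaves the hydroxyphenyl half as the only phenoxide, in an aprotic medium and with both rings A still benzylated, so that the quinone methide relay to the 2'',3''-trans tetrabenzyl ether phenol F9 is separated from the polyphenol stage. Hydrogenolysis of F9 (H2, Pd/C) then gives 18 directly.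

3. Step 5. DDQ may over-oxidise the product or cause oxidative phenol coupling, and the quinone methides may tautomerise to cinnamic acids in competition with lactonisation. Fallback, from 6 back to 7: silylation (t-BuMe2SiCl, imidazole, DMF; then AcOH/THF/H2O to hydrolyse the silyl esters) gives the bis(silyl ether) diacid F10. Radical benzylic C–H lactonisation (PhI(OAc)2, KBr, CH2Cl2, 23 °C; the benzylic bromide is displaced by the 1,4-carboxylate) gives the bis(silyl ether) dilactone F11, and HF·pyridine returns 7.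

Further compounds
F1 | step 10 | (2S,3S)-2-{(S)-[4-(benzyloxy)phenyl](hydroxy)methyl}-3-[(S)-hydroxy(4-methoxyphenyl)methyl]-N1,N4-dimethoxy-N1,N4-dimethylbutanediamide | COc1ccc(cc1)[C@@H](O)[C@@H](C(=O)N(C)OC)[C@H](C(=O)N(C)OC)[C@H](O)c1ccc(OCc2ccccc2)cc1
F2 | step 10 | bis(triethylsilyl) ether of F1 | COc1ccc(cc1)[C@@H](O[Si](CC)(CC)CC)[C@@H](C(=O)N(C)OC)[C@H](C(=O)N(C)OC)[C@H](O[Si](CC)(CC)CC)c1ccc(OCc2ccccc2)cc1
F3 | step 10 | (1S,2S,3S,4S)-2,3-bis[2,4-bis(benzyloxy)-6-fluorobenzoyl]-1-[4-(benzyloxy)phenyl]-4-(4-methoxyphenyl)-1,4-bis(triethylsilyloxy)butane | COc1ccc(cc1)[C@@H](O[Si](CC)(CC)CC)[C@@H](C(=O)c1c(F)cc(OCc2ccccc2)cc1OCc1ccccc1)[C@H](C(=O)c1c(F)cc(OCc2ccccc2)cc1OCc1ccccc1)[C@H](O[Si](CC)(CC)CC)c1ccc(OCc2ccccc2)cc1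
F4 | step 10 | (1S,2S,3S,4S)-2,3-bis[2,4-bis(benzyloxy)-6-fluorobenzoyl]-1-[4-(benzyloxy)phenyl]-4-(4-methoxyphenyl)butane-1,4-diol | COc1ccc(cc1)[C@@H](O)[C@@H](C(=O)c1c(F)cc(OCc2ccccc2)cc1OCc1ccccc1)[C@H](C(=O)c1c(F)cc(OCc2ccccc2)cc1OCc1ccccc1)[C@H](O)c1ccc(OCc2ccccc2)cc1
F5 | step 12 | (3S,3aS,6S,6aS)-3-[4-(tert-butyldimethylsilyloxy)phenyl]-6-(4-methoxyphenyl)tetrahydro-1H,3H-furo[3,4-c]furan-1,4-dione | COc1ccc(cc1)[C@H]1OC(=O)[C@@H]2[C@@H](c3ccc(O[Si](C)(C)C(C)(C)C)cc3)OC(=O)[C@H]12
F6 | step 12 | dilithium bis-lactolate from F5 and 13 (silyl analogue of 14) | COc1ccc(cc1)[C@H]1OC(O[Li])(c3c(F)cc(OCc4ccccc4)cc3OCc3ccccc3)[C@@H]2[C@@H](c3ccc(O[Si](C)(C)C(C)(C)C)cc3)OC(O[Li])(c3c(F)cc(OCc4ccccc4)cc3OCc3ccccc3)[C@H]12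
F7 | step 12 | dilithium dialkoxide from F6 (silyl analogue of 15) | COc1ccc(cc1)[C@@H](O[Li])[C@@H](C(=O)c1c(F)cc(OCc2ccccc2)cc1OCc1ccccc1)[C@H](C(=O)c1c(F)cc(OCc2ccccc2)cc1OCc1ccccc1)[C@H](O[Li])c1ccc(O[Si](C)(C)C(C)(C)C)cc1
F8 | step 12 | (2S,3S)-5,7-bis(benzyloxy)-3-{(2S,3S)-5,7-bis(benzyloxy)-2-[4-(tert-butyldimethylsilyloxy)phenyl]-4-oxochroman-3-yl}-2-(4-methoxyphenyl)chroman-4-one | COc1ccc([C@H]2Oc3cc(OCc4ccccc4)cc(OCc4ccccc4)c3C(=O)[C@H]2[C@@H]2C(=O)c3c(OCc4ccccc4)cc(OCc4ccccc4)cc3O[C@@H]2c2ccc(O[Si](C)(C)C(C)(C)C)cc2)cc1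
F9 | step 12 | (2S,3S)-5,7-bis(benzyloxy)-3-[(2R,3S)-5,7-bis(benzyloxy)-2-(4-hydroxyphenyl)-4-oxochroman-3-yl]-2-(4-methoxyphenyl)chroman-4-one | COc1ccc([C@H]2Oc3cc(OCc4ccccc4)cc(OCc4ccccc4)c3C(=O)[C@H]2[C@@H]2C(=O)c3c(OCc4ccccc4)cc(OCc4ccccc4)cc3O[C@H]2c2ccc(O)cc2)cc1
F10 | step 5 | (2R,3R)-2,3-bis[4-(tert-butyldimethylsilyloxy)benzyl]succinic acid | OC(=O)[C@H](Cc1ccc(O[Si](C)(C)C(C)(C)C)cc1)[C@@H](Cc1ccc(O[Si](C)(C)C(C)(C)C)cc1)C(O)=O
F11 | step 5 | (3S,3aS,6S,6aS)-3,6-bis[4-(tert-butyldimethylsilyloxy)phenyl]tetrahydro-1H,3H-furo[3,4-c]furan-1,4-dione | CC(C)(C)[Si](C)(C)Oc1ccc(cc1)[C@H]1OC(=O)[C@@H]2[C@@H](c3ccc(O[Si](C)(C)C(C)(C)C)cc3)OC(=O)[C@H]12
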